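## Analysis of the target

Target 17 is 4-[(2S,3R)-3-(hydroxymethyl)-5-(3-hydroxypropyl)-7-methoxy-2,3-dihydro-1-benzofuran-2-yl]-2,6-dimethoxyphenol. Re-reading the SMILES gives C2 = S and C3 = R, with the aryl group and the CH2OH group on opposite faces (trans).

- Ring A is a benzene ring with O1 on C7a, a methoxy group on C7 and a 3-hydroxypropyl chain on C5. The dihydrofuran ring contains O1, C2 and C3. Ring B, on C2, is a 4-hydroxy-3,5-dimethoxyphenyl group.
- The only stereocentres are the adjacent C2 and C3. Both are benzylic, and neither has a neighbouring functional group that could direct a reagent.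
- The C2–O1 bond is a benzylic ether para to a free phenol. It can ionise to a para-quinone methide in acid or base (epimerisation, ring opening) and it is open to hydrogenolysis.
- The free phenol and both alkoxy-rich rings are sensitive to oxidants.
- The difficulty is to set the absolute configuration of two contiguous benzylic centres in a five-membered ring and to end with the trans relation without relying on equilibration of the labile final compound.
- The strategy rests on C3. It carries C2, ring A carbon C3a and exactly one exocyclic carbon. If that exocyclic carbon is placed between C3 and C3a, the skeleton becomes a chroman-4-one (flavanone) with the exocyclic carbon as the C4 carbonyl. The dihydrobenzofuran is therefore the ring-contracted form of a flavanone in which ring A has moved from C4 to C3.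
- That flavanone has a single stereocentre, C2, which is the same carbon as C2 of the target.

## Retrosynthetic reasoning

**17 to 16.** The last operation is removal of two benzyl ethers. The ring B phenol is masked because a free para-hydroxyl would make C2–O1 labile and would be oxidised in the key step. The chain hydroxyl is masked so that it stays out of orthoester exchange and of the organometallic steps. One hydrogenolysis removes both groups.

**16 to 15.** The CH2OH group on C3 is traced back to a methyl ester. The ester carbon is the atom that the key step pushes out of the ring, so only a hydride reduction lies between the key step and the protected target.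

**15 to 12 (key disconnection).** The C3–C3a bond is cut and C3a is reconnected to the ester carbon. This turns the 2,3-disubstituted dihydrobenzofuran into flavanone 12.

- Two stereocentres become one, and the trans relation is left to the mechanism of the forward step.
- The forward reaction must oxidise C3 through enol ether 13 and the iodane 14, make ring A carbon C4a migrate from C4 to C3, and leave the old carbonyl carbon as the ester.
- No cut of O1–C2 or C2–C3 simplifies the problem as much, because those cuts leave both stereocentres to be set in an open chain.

**12 to 7 and 11.** The bond between C2 and ring B is cut. A catalytic enantioselective conjugate addition of boronic acid 11 to chromone 7 forms this bond and sets C2, the only stereocentre the route has to create by external control. The cut is convergent and divides the molecule into two pieces of similar size.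

**7 to 4 and 5.** The bond between C6 of the chromone and the first chain carbon is cut. Hydroboration of alkene 5 gives alkylborane 6, which is coupled with bromide 4, so the chain arrives with its benzyl ether already in place. This is preferred over starting from a phenol that already carries the chain. Ortho-acylation of such a phenol competes with acylation para to the methoxy group, and the chain hydroxyl would then need protection in the presence of a more acidic phenol.

**4 to 2 to 1.** The pyranone ring is opened at O1–C2, and C2 is removed as a one-carbon unit introduced by an amide acetal through enaminone 3. The bromine of 2 goes back to hydroxyacetophenone 1. In 1 the hydroxyl group (para) and the acetyl group (meta) direct to the same carbon, so the regiochemistry is not in doubt.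

**11 to 9 to 8.** The C–B bond comes from the C–Br bond of 9 through aryllithium 10, and the benzyl ether comes from phenol 8.

## Alternatives that were turned down

**Alternative 1: ring A built last by a pyrone cycloaddition.**

- Disconnection: C3a–C4 and C7a–C7. Ring A is assembled on a finished oxygen heterocycle.
- Forward key step: the cyclic silyl ketene acetal A1 adds across C3 and C6 of the 2-pyrone A2. Decarboxylation and loss of the silyloxy group then aromatise the adduct to the benzofuran A3.
- For it: C2 and C3 are fixed in a small ring before the key step and are only spectators in it. No oxidant comes near the electron-rich rings. The polarity of A1 and A2 matches the required regiochemistry. On the independence of the stereochemistry from the key step this route is stronger than the chosen one.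
- Against it: A3 carries bromine on C7 and an ester on C5, where the target has a methoxy group and a three-carbon alcohol chain. A C–O coupling on a hindered, electron-rich bromide and a two-carbon homologation with reductions must follow, at least five further steps. A1 must itself first be made in enantiopure form over several steps.
- Comparison: the chosen route has both ring A substituents in place from intermediate 7 onwards and needs two steps after the key step. What it gives up is the independence of C3 from the key step.

**Alternative 2: furan–yne cascade forming ring A and the heterocycle together.**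

- Disconnection: C3a–C7a and C6–C7.
- Forward key step: with a cationic phosphine complex of monovalent gold, the furan carbon of the ynol ether A4 attacks the oxygen-bearing alkyne carbon. The opened furan recloses on the terminal alkyne carbon, and the phenol A5 results.
- For it: two rings form in one atom-economical step, and the stereocentres are set beforehand on an open chain. In bond formation per step it is equal to or better than the chosen key step.
- Against it:
  - A4 is an ethynyl ether of a secondary benzylic alcohol with a hydrogen on C3. Such ethers fragment by a retro-ene path and hydrate easily.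
  - Once gold activates the alkyne, the benzylic C2–O bond can ionise, which puts C2 at risk.
  - C3 is a furfurylic centre and is acid-sensitive.
  - The 2,4-disubstituted furan needs a synthesis of its own.
  - The position of the new hydroxyl group is not secured for an oxygen-substituted alkyne.
  - A5 still needs O-methylation, desilylation and debenzylation.
- Comparison: the chosen route reaches its key-step precursor 12 in four linear steps from a commercial ketone and uses a substrate class for which the key reaction is known.

**Alternative 3: asymmetric Prins hydroxymethylation ended by the phenol.**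

- Disconnection: the C3–CH2OH bond and O1–C2.
- Forward key step: the (E)-2-hydroxystilbene A6 attacks formaldehyde A7 inside a confined chiral imidodiphosphorimidate acid. The ring A hydroxyl then closes on the para-quinone methide at C2 to give the acetate A8.
- For it: it is the shortest route. A6 is one olefination or Heck reaction away from simple arenes, no phenol protection is needed, and one catalytic step would make a C–C bond, a C–O bond, the ring and both stereocentres. On step count and convergence it is clearly stronger than the chosen route.
- Against it:
  - The ortho-hydroxyl of ring A stabilises a cation on C3 about as well as the para-hydroxyl of ring B stabilises one on C2. Attack through the wrong alkene carbon is therefore not excluded.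
  - A7 with a strong acid can hydroxymethylate electron-rich phenols and can convert the product alcohol into formals or dioxanes, the usual Prins outcome with aryl alkenes.
  - Enantiofacial control on an unfunctionalised stilbene bearing two free phenols is uncertain.
  - The C2–O1 bond of A8 can re-ionise under the acid.
- Comparison: the chosen route is longer, but every step is a known reaction type. C2 is set by a catalytic addition with precedent on chromones, and C3 follows from C2 by mechanism.

Key step: step 7

Assumption: (R)-t-BuPyOx is taken to be the ligand antipode that gives the (2S)-flavanone, by transferring the facial sense known for cyclic enones to the chromone. If the sense is the opposite, the (S)-ligand is used and nothing else changes.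

## Steps

Step 1
Reactants: 1 1-(2-hydroxy-3-methoxyphenyl)ethanone
Product: 2 1-(5-bromo-2-hydroxy-3-methoxyphenyl)ethanone
Conditions: NBS (1.05 equiv), MeCN, 0 °C to rt
Reagents that add atoms: N-bromosuccinimide, O=C1CCC(=O)N1Br
Why: Electrophilic aromatic bromination; the free hydroxyl directs para and the acetyl group meta, both to C5, and without added acid the activated ring should react well before the methyl ketone is brominated.

Step 2
Reactants: 2 1-(5-bromo-2-hydroxy-3-methoxyphenyl)ethanone
Product: 4 6-bromo-8-methoxy-4H-chromen-4-one, via enaminone 3 (not isolated)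
Conditions: Me2NCH(OMe)2, toluene, 100 °C; evaporate; conc. HCl, CH2Cl2, 40 °C
Reagents that add atoms: N,N-dimethylformamide dimethyl acetal, COC(OC)N(C)C
Why: Enaminone route to chromones: the methyl ketone condenses with the amide acetal to give 3, and acid then brings about conjugate addition of the phenol and loss of dimethylamine; the aryl bromide is inert.

Step 3
Reactants: 4 6-bromo-8-methoxy-4H-chromen-4-one, 5 allyl benzyl ether
Product: 7 6-(3-benzyloxypropyl)-8-methoxy-4H-chromen-4-one, via alkylborane 6 (not isolated)
Conditions: 5 (1.5 equiv), 9-BBN-H (1.4 equiv), THF, 0 °C to rt; then 4, PdCl2(dppf) (5 mol%), aq. K3PO4, DMF, 55 °C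
Reagents that add atoms: none
Why: Anti-Markovnikov hydroboration of the terminal alkene gives primary alkylborane 6, which couples with the aryl bromide in a B-alkyl Suzuki–Miyaura reaction; the dppf ligand favours reductive elimination over β-hydride elimination, and the slight excess of alkene over borane leaves no B–H to reduce the pyranone.

Step 4
Reactants: 8 4-bromo-2,6-dimethoxyphenol
Product: 9 2-(benzyloxy)-5-bromo-1,3-dimethoxybenzene
Conditions: BnBr, K2CO3, DMF, 50 °C
Reagents that add atoms: benzyl bromide, BrCc1ccccc1
Why: Williamson ether synthesis; the hindered phenoxide is still alkylated readily by the reactive benzylic halide in a dipolar aprotic solvent.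

Step 5
Reactants: 9 2-(benzyloxy)-5-bromo-1,3-dimethoxybenzene
Product: 11 (4-benzyloxy-3,5-dimethoxyphenyl)boronic acid, via aryllithium 10 (not isolated)
Conditions: n-BuLi, THF, −78 °C; B(OiPr)3, −78 °C to rt; 1 M HCl
Reagents that add atoms: triisopropyl borate, CC(C)OB(OC(C)C)OC(C)C; water, O
Why: Bromine–lithium exchange is much faster at −78 °C than deprotonation of the benzyl ether; the aryllithium is trapped by the borate and the ester is hydrolysed to the boronic acid on acidic work-up.

Step 6
Reactants: 7 6-(3-benzyloxypropyl)-8-methoxy-4H-chromen-4-one, 11 (4-benzyloxy-3,5-dimethoxyphenyl)boronic acid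
Product: 12 (2S)-2-(4-benzyloxy-3,5-dimethoxyphenyl)-6-(3-benzyloxypropyl)-8-methoxychroman-4-one
Conditions: Pd(OCOCF3)2 (5 mol%), (R)-t-BuPyOx [(R)-4-tert-butyl-2-(pyridin-2-yl)-4,5-dihydrooxazole] (6 mol%), NH4PF6 (30 mol%), H2O (5 equiv), 11 (2 equiv), ClCH2CH2Cl, 60 °C
Reagents that add atoms: none
Why: Asymmetric conjugate addition of an arylboronic acid to a chromone under cationic divalent palladium with a pyridine-oxazoline ligand: transmetalation gives an arylpalladium species, the chromone C2=C3 bond inserts, and water protonates the palladium enolate. The tert-butyl group of the ligand differentiates the two faces of the chromone in the insertion and so sets C2.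

Step 7
Reactants: 12 (2S)-2-(4-benzyloxy-3,5-dimethoxyphenyl)-6-(3-benzyloxypropyl)-8-methoxychroman-4-one
Product: 15 methyl (2S,3S)-2-(4-benzyloxy-3,5-dimethoxyphenyl)-5-(3-benzyloxypropyl)-7-methoxy-2,3-dihydro-1-benzofuran-3-carboxylate, via enol ether 13 (not isolated), via iodane ketal 14 (not isolated)
Conditions: HC(OMe)3, conc. H2SO4, rt, 1 h; then PhI(OAc)2 (1.2 equiv), rt; aq. NaHCO3
Reagents that add atoms: trimethyl orthoformate, COC(OC)OC; water, O
Why: Acid and HC(OMe)3 convert ketone 12 into enol ether 13, whose C3 attacks the trivalent iodine centre of protonated PhI(OAc)2 on the face anti to the C2 aryl group, and methanol capture of the oxocarbenium ion gives the trans iodane ketal 14. In 14 the equatorial C3–I bond lies antiperiplanar to the C4–C4a bond, so loss of iodobenzene goes with a 1,2-shift of ring A carbon C4a from C4 to C3, and the resulting dimethoxycarbenium ion ends as the methyl ester through the orthoester on aqueous work-up. The closest known reaction type is the oxidative rearrangement of flavanones with hypervalent iodine reagents or Tl(NO3)3 in trimethyl orthoformate to methyl trans-2-aryl-2,3-dihydrobenzofuran-3-carboxylates. The dihydrofuran ring is closed by ring contraction, that is by forming C3–C3a inside the existing O1–C2–C3 unit, not by an end-to-end cyclisation. C3 is the new stereocentre: anti attack of iodine relative to the C2 aryl group followed by inversion at C3 in the shift should place the ester trans to the aryl group, which is also the more stable arrangement, while C2 is not touched and keeps its configuration. The step needs migration of ring A and not of ring B (isoflavone path) or simple elimination (flavone path): the diequatorial conformer of 14 aligns only the ring A bond with the leaving group, C4a is activated by the ortho oxygen O1, and ring B is a moderate migrating group because its methoxy groups are meta to the migrating carbon and the flanked benzyloxy group is twisted out of conjugation. Ketal formation before the oxidant is added blocks retro-oxa-Michael opening at C2, and the benzyl ethers keep the ring B oxygen and the chain oxygen out of the oxidation.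

Step 8
Reactants: 15 methyl (2S,3S)-2-(4-benzyloxy-3,5-dimethoxyphenyl)-5-(3-benzyloxypropyl)-7-methoxy-2,3-dihydro-1-benzofuran-3-carboxylate
Product: 16 [(2S,3R)-2-(4-benzyloxy-3,5-dimethoxyphenyl)-5-(3-benzyloxypropyl)-7-methoxy-2,3-dihydro-1-benzofuran-3-yl]methanol
Conditions: LiAlH4, THF, −20 to 0 °C; H2O, aq. NaOH
Reagents that add atoms: none
Why: Hydride reduction of the ester to the primary alcohol; at low temperature reduction should outrun enolisation at C3, so neither epimerisation nor β-elimination of the phenoxide is expected, and the descriptor at C3 changes from S to R only because the substituent priorities change.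

Step 9
Reactants: 16 [(2S,3R)-2-(4-benzyloxy-3,5-dimethoxyphenyl)-5-(3-benzyloxypropyl)-7-methoxy-2,3-dihydro-1-benzofuran-3-yl]methanol
Product: 17 4-[(2S,3R)-3-(hydroxymethyl)-5-(3-hydroxypropyl)-7-methoxy-2,3-dihydro-1-benzofuran-2-yl]-2,6-dimethoxyphenol
Conditions: H2 (1 atm), 10% Pd/C, EtOAc–MeOH, rt, stopped after uptake of 2 equiv
Reagents that add atoms: none
Why: Catalytic hydrogenolysis of the aryl benzyl ether and the alkyl benzyl ether; both are cleaved faster than the cyclic benzylic C2–O1 bond, which is kept intact by stopping at two equivalents of hydrogen.

## Compound list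

1 | 1-(2-hydroxy-3-methoxyphenyl)ethanone | CC(=O)c1cccc(OC)c1O | starting material
2 | 1-(5-bromo-2-hydroxy-3-methoxyphenyl)ethanone | CC(=O)c1cc(Br)cc(OC)c1O | intermediate
3 | (E)-1-(5-bromo-2-hydroxy-3-methoxyphenyl)-3-(dimethylamino)prop-2-en-1-one | CN(C)/C=C/C(=O)c1cc(Br)cc(OC)c1O | intermediate
4 | 6-bromo-8-methoxy-4H-chromen-4-one | COc1cc(Br)cc2c(=O)ccoc12 | intermediate
5 | allyl benzyl ether | C=CCOCc1ccccc1 | starting material
6 | 9-(3-benzyloxypropyl)-9-borabicyclo[3.3.1]nonane | C(CCB1C2CCCC1CCC2)OCc1ccccc1 | intermediate
7 | 6-(3-benzyloxypropyl)-8-methoxy-4H-chromen-4-one | COc1cc(CCCOCc2ccccc2)cc2c(=O)ccoc12 | intermediate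
8 | 4-bromo-2,6-dimethoxyphenol | COc1cc(Br)cc(OC)c1O | starting material
9 | 2-(benzyloxy)-5-bromo-1,3-dimethoxybenzene | COc1cc(Br)cc(OC)c1OCc1ccccc1 | intermediate
10 | (4-benzyloxy-3,5-dimethoxyphenyl)lithium | [Li]c1cc(OC)c(OCc2ccccc2)c(OC)c1 | intermediate
11 | (4-benzyloxy-3,5-dimethoxyphenyl)boronic acid | COc1cc(B(O)O)cc(OC)c1OCc1ccccc1 | intermediate
12 | (2S)-2-(4-benzyloxy-3,5-dimethoxyphenyl)-6-(3-benzyloxypropyl)-8-methoxychroman-4-one | COc1cc([C@@H]2CC(=O)c3cc(CCCOCc4ccccc4)cc(OC)c3O2)cc(OC)c1OCc1ccccc1 | intermediate
13 | (2S)-2-(4-benzyloxy-3,5-dimethoxyphenyl)-6-(3-benzyloxypropyl)-4,8-dimethoxy-2H-chromene | COc1cc([C@@H]2C=C(OC)c3cc(CCCOCc4ccccc4)cc(OC)c3O2)cc(OC)c1OCc1ccccc1 | intermediate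
14 | (2R,3R)-2,3-trans-3-[acetoxy(phenyl)-λ3-iodanyl]-2-(4-benzyloxy-3,5-dimethoxyphenyl)-6-(3-benzyloxypropyl)-4,4,8-trimethoxychromane (C2 arranged in space as in 12; its descriptor changes because iodine raises the priority of C3) | COc1cc([C@@H]2[C@@H](I(OC(C)=O)c3ccccc3)C(OC)(OC)c3cc(CCCOCc4ccccc4)cc(OC)c3O2)cc(OC)c1OCc1ccccc1 | intermediate
15 | methyl (2S,3S)-2-(4-benzyloxy-3,5-dimethoxyphenyl)-5-(3-benzyloxypropyl)-7-methoxy-2,3-dihydro-1-benzofuran-3-carboxylate (2,3-trans) | COc1cc([C@H]2Oc3c(OC)cc(CCCOCc4ccccc4)cc3[C@@H]2C(=O)OC)cc(OC)c1OCc1ccccc1 | intermediate
16 | [(2S,3R)-2-(4-benzyloxy-3,5-dimethoxyphenyl)-5-(3-benzyloxypropyl)-7-methoxy-2,3-dihydro-1-benzofuran-3-yl]methanol | COc1cc([C@H]2Oc3c(OC)cc(CCCOCc4ccccc4)cc3[C@@H]2CO)cc(OC)c1OCc1ccccc1 | intermediate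
17 | 4-[(2S,3R)-3-(hydroxymethyl)-5-(3-hydroxypropyl)-7-methoxy-2,3-dihydro-1-benzofuran-2-yl]-2,6-dimethoxyphenol | COc1cc([C@H]2Oc3c(OC)cc(CCCO)cc3[C@@H]2CO)cc(OC)c1O | target

## Step count and risk

Total step count: 9. Longest linear sequence: 7 steps (steps 1, 2, 3, 6, 7, 8, 9); the boronic acid branch (steps 4 and 5) joins at step 6.

**Step 7 (key step).** Three things are most likely to go wrong.

- Loss of the iodane by elimination (flavone) or migration of ring B from C2 to C3 (isoflavone) instead of the ring A shift. This happens if the diaxial conformer of 14 is populated or if ring B turns out a better migrating group than expected.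
- Oxidation of the alkoxy-rich arenes by the trivalent iodine reagent under strong acid.
- Erosion of enantiopurity by retro-oxa-Michael opening at C2 before the ketone is fully converted into 13.

Fallback, setting out from 12 and returning at 15: the same ring A shift is carried out through a carbene instead of an iodane. Deprotonation of 12 with LiN(SiMe3)2 at −78 °C and C-acylation with 2,2,2-trifluoroethyl trifluoroacetate should give the 3-trifluoroacetyl ketone F1. Detrifluoroacetylative diazo transfer with methanesulfonyl azide and Et3N should give the 3-diazo ketone F2. Irradiation in methanol (Wolff rearrangement) moves C4a from C4 to C3 and gives the ketene F3. Methanol traps F3 as ester 15 together with its cis epimer F4, and brief equilibration with DBU should converge on trans 15.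

**Step 6.** Insufficient facial discrimination, or incomplete conversion through protodeboronation of the electron-rich boronic acid and the lower reactivity of the 8-methoxy chromone, would leave 12 with inadequate enantiopurity.

Fallback, setting out from 7 and 11 and returning at 12: the addition is run with Pd(OCOCF3)2 and achiral 2,2'-bipyridine to give the racemic flavanone F5. F5 is then resolved by asymmetric transfer hydrogenation with RuCl[(R,R)-TsDPEN](p-cymene) in HCO2H–Et3N, stopped near half conversion. The catalyst antipode is taken as the one that reduces the (2R)-ketone faster, to the cis-flavan-4-ol F6. This leaves (2S)-ketone 12, which is separated by chromatography.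

**Step 3.** Hydroxide or phosphate may add to C2 of the chromone and open the pyranone ring during the coupling, and slow transmetalation of the alkylborane would allow protodebromination.

Fallback, setting out from 2 and 6 and returning at 7: the order of events is changed so that no chromone meets the base. Bromophenol 2 is coupled with 6 under the same catalyst with one more equivalent of base to give the hydroxy ketone F7. F7 is condensed with the amide acetal to the enaminone F8, which is cyclised with acid to 7 as in step 2.

**Step 9.** Over-reduction by hydrogenolysis of the benzylic C2–O1 ring bond is the main danger. Once the ring B phenol is free this bond is a para-hydroxybenzyl ether and is more labile.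

Fallback, setting out from 16 and returning at 17: non-reductive cleavage of both benzyl ethers with BCl3 and pentamethylbenzene as cation scavenger in CH2Cl2 at −78 °C. No new compound is made on this way (none F0).

## Further compounds

F1 | step 7 | (2S)-2-(4-benzyloxy-3,5-dimethoxyphenyl)-6-(3-benzyloxypropyl)-8-methoxy-3-(trifluoroacetyl)chroman-4-one (C3 unassigned, enolisable) | COc1cc([C@@H]2C(C(=O)C(F)(F)F)C(=O)c3cc(CCCOCc4ccccc4)cc(OC)c3O2)cc(OC)c1OCc1ccccc1
F2 | step 7 | (2R)-2-(4-benzyloxy-3,5-dimethoxyphenyl)-6-(3-benzyloxypropyl)-3-diazo-8-methoxychroman-4-one (C2 arranged in space as in 12) | COc1cc([C@@H]2C(=[N+]=[N-])C(=O)c3cc(CCCOCc4ccccc4)cc(OC)c3O2)cc(OC)c1OCc1ccccc1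
F3 | step 7 | [(2R)-2-(4-benzyloxy-3,5-dimethoxyphenyl)-5-(3-benzyloxypropyl)-7-methoxy-1-benzofuran-3(2H)-ylidene]methanone (ketene; C2 arranged in space as in 15) | COc1cc([C@H]2Oc3c(OC)cc(CCCOCc4ccccc4)cc3C2=C=O)cc(OC)c1OCc1ccccc1
F4 | step 7 | methyl (2S,3R)-2-(4-benzyloxy-3,5-dimethoxyphenyl)-5-(3-benzyloxypropyl)-7-methoxy-2,3-dihydro-1-benzofuran-3-carboxylate (2,3-cis) | COc1cc([C@H]2Oc3c(OC)cc(CCCOCc4ccccc4)cc3[C@H]2C(=O)OC)cc(OC)c1OCc1ccccc1
F5 | step 6 | racemic 2-(4-benzyloxy-3,5-dimethoxyphenyl)-6-(3-benzyloxypropyl)-8-methoxychroman-4-one | COc1cc(C2CC(=O)c3cc(CCCOCc4ccccc4)cc(OC)c3O2)cc(OC)c1OCc1ccccc1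
F6 | step 6 | (2R,4R)-2-(4-benzyloxy-3,5-dimethoxyphenyl)-6-(3-benzyloxypropyl)-8-methoxychroman-4-ol (2,4-cis) | COc1cc([C@H]2C[C@@H](O)c3cc(CCCOCc4ccccc4)cc(OC)c3O2)cc(OC)c1OCc1ccccc1
F7 | step 3 | 1-[5-(3-benzyloxypropyl)-2-hydroxy-3-methoxyphenyl]ethanone | CC(=O)c1cc(CCCOCc2ccccc2)cc(OC)c1O
F8 | step 3 | (E)-1-[5-(3-benzyloxypropyl)-2-hydroxy-3-methoxyphenyl]-3-(dimethylamino)prop-2-en-1-one | CN(C)/C=C/C(=O)c1cc(CCCOCc2ccccc2)cc(OC)c1O
F0 | step 9 | none | none
A1 | alternative 1 | 4,5-trans-5-(4-benzyloxy-3,5-dimethoxyphenyl)-2-(tert-butyldimethylsilyloxy)-4-(tert-butyldimethylsilyloxymethyl)-4,5-dihydrofuran, configured as C2 and C3 of 17 | COc1cc([C@H]2OC(O[Si](C)(C)C(C)(C)C)=C[C@@H]2CO[Si](C)(C)C(C)(C)C)cc(OC)c1OCc1ccccc1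
A2 | alternative 1 | methyl 3-bromo-2-oxo-2H-pyran-5-carboxylate | COC(=O)C1=COC(=O)C(Br)=C1
A3 | alternative 1 | methyl (2S,3R)-2-(4-benzyloxy-3,5-dimethoxyphenyl)-7-bromo-3-(tert-butyldimethylsilyloxymethyl)-2,3-dihydro-1-benzofuran-5-carboxylate | COc1cc([C@H]2Oc3c(Br)cc(C(=O)OC)cc3[C@@H]2CO[Si](C)(C)C(C)(C)C)cc(OC)c1OCc1ccccc1
A4 | alternative 2 | ethynyl ether of 1-(4-benzyloxy-3,5-dimethoxyphenyl)-3-(tert-butyldimethylsilyloxy)-2-{4-[3-(tert-butyldimethylsilyloxy)propyl]furan-2-yl}propan-1-ol, configured as C2 and C3 of 17 | COc1cc([C@@H](OC#C)[C@@H](CO[Si](C)(C)C(C)(C)C)c2cc(CCCO[Si](C)(C)C(C)(C)C)co2)cc(OC)c1OCc1ccccc1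
A5 | alternative 2 | (2S,3R)-2-(4-benzyloxy-3,5-dimethoxyphenyl)-3-(tert-butyldimethylsilyloxymethyl)-5-[3-(tert-butyldimethylsilyloxy)propyl]-2,3-dihydro-1-benzofuran-7-ol | COc1cc([C@H]2Oc3c(O)cc(CCCO[Si](C)(C)C(C)(C)C)cc3[C@@H]2CO[Si](C)(C)C(C)(C)C)cc(OC)c1OCc1ccccc1
A6 | alternative 3 | 3-{4-hydroxy-3-[(E)-2-(4-hydroxy-3,5-dimethoxyphenyl)ethenyl]-5-methoxyphenyl}propyl acetate | COc1cc(/C=C/c2cc(CCCOC(C)=O)cc(OC)c2O)cc(OC)c1O
A7 | alternative 3 | formaldehyde | C=O
A8 | alternative 3 | 3-[(2S,3R)-2-(4-hydroxy-3,5-dimethoxyphenyl)-3-(hydroxymethyl)-7-methoxy-2,3-dihydro-1-benzofuran-5-yl]propyl acetate | COc1cc([C@H]2Oc3c(OC)cc(CCCOC(C)=O)cc3[C@@H]2CO)cc(OC)c1O
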